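C1 ketone, C2=C3(CH3), cyclobutane C4–C5–C11–C10, C6 = C(CH3)2, C7 O-angeloyl, C8 O-2-methylbutanoyl, C9 OH, C10 quaternary C–CH3 (longipinane numbering). Once the skeleton is complete, only the C1–C3 bridge is adjusted: C2 ketone → C1/C2 diosphenol → enol triflate → enone.
Key disconnection C4–C10: Cp2TiCl opens a C9–C10 epoxide in a cis-fused bicyclo[5.4.0]undecenone, and the C10 radical attacks C4 of a C2 enone across the ring. This one bond closes the cyclobutane and, with it, the seven-membered ring C4–C5–C6–C7–C8–C9–C10.
Enabling feature: the free C9 carbinol next to quaternary C10 is the retron of a trisubstituted epoxide, hence of a tertiary radical. C10 and C4 are also 1,3-related across the C11–C5 bond of the ring C1–C2–C3–C4–C5–C11, where the bulky C6 on C5 forces C10 on C11 into the axial site above the enone β-carbon.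
The bicycle comes from ring-closing metathesis (C9=C10), hydroxyl-directed epoxidation and two acylations. C7/C8 come from a reagent-controlled alkoxyallylboration, and C5–C6 from an Ireland–Claisen rearrangement of the isobutyrate of (1S,4R)-p-mentha-2,8-dien-1-ol.
Ring order: six-membered ring (bought) → seven-membered ring through C11 (step 7) → cyclobutane plus seven-membered ring through C4 (step 11).

Key step: step 11

Assumption: the 2-methylbutanoyl stereocentre of the given structure is R; compounds 1, 2, 9, 12, 18 and (+)-Ipc2BOMe are bought; the numbering above is used for all intermediates ("4,10-seco" = C4–C10 bond still missing); α is the face of the carbocycle C5–C6–C7–C8–C9–C10–C11 that carries H-5 and H-11, and β is the face that carries C4 and C1.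

Step 1
Reactants: 1 (1S,4R)-p-mentha-2,8-dien-1-ol; 2 2-methylpropanoyl chloride
Product: 3 (1S,4R)-1-methyl-4-(prop-1-en-2-yl)cyclohex-2-en-1-yl 2-methylpropanoate
Conditions: n-BuLi, THF, −78 °C; then 2, −78 → 0 °C
Reagents that add atoms: none
Why: O-acylation of the lithium alkoxide of a tertiary allylic alcohol with an acid chloride, in which the C3–O bond stays intact so that no stereocentre is touched.

Step 2
Reactants: 3 (1S,4R)-1-methyl-4-(prop-1-en-2-yl)cyclohex-2-en-1-yl 2-methylpropanoate
Product: 6 2-methyl-2-[(1S,6R)-3-methyl-6-(prop-1-en-2-yl)cyclohex-2-en-1-yl]propanoic acid, via silyl ketene acetal 4 (not isolated), via trimethylsilyl ester 5 (not isolated)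
Conditions: LDA, THF, −78 °C; Me3SiCl, −78 → 60 °C; then 1 M HCl
Reagents that add atoms: chlorotrimethylsilane C[Si](C)(C)Cl (retained only in 4 and 5)
Why: Ireland–Claisen rearrangement in which the silyl ketene acetal (no E/Z issue, both α-substituents are methyl) shifts suprafacially across C3–C4–C5 from the conformer with pseudo-axial C3–O and pseudo-equatorial isopropenyl, so that the C5–C6 bond and quaternary C6 arise on the face that carried the oxygen, cis to the isopropenyl group on C11, and the C3 stereocentre is traded for C5.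

Step 3
Reactants: 6 2-methyl-2-[(1S,6R)-3-methyl-6-(prop-1-en-2-yl)cyclohex-2-en-1-yl]propanoic acid
Product: 7 2-methyl-2-[(1S,6R)-3-methyl-6-(prop-1-en-2-yl)cyclohex-2-en-1-yl]propan-1-ol
Conditions: LiAlH4, Et2O, 0 → 25 °C
Reagents that add atoms: none
Why: Hydride reduction of a carboxylic acid to the neopentyl alcohol, to which the isolated olefins and both stereocentres are inert.

Step 4
Reactants: 7 2-methyl-2-[(1S,6R)-3-methyl-6-(prop-1-en-2-yl)cyclohex-2-en-1-yl]propan-1-ol
Product: 8 2-methyl-2-[(1S,6R)-3-methyl-4-oxo-6-(prop-1-en-2-yl)cyclohex-2-en-1-yl]propanal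
Conditions: CrO3, 3,5-dimethylpyrazole, CH2Cl2, −20 °C
Reagents that add atoms: chromium trioxide O=[Cr](=O)=O
Why: Allylic oxidation with the complex of hexavalent chromium and 3,5-dimethylpyrazole, which also takes the primary alcohol to the non-enolisable aldehyde; of the ring allylic positions only C2 is a CH2 (C5 is tertiary and shielded), so the carvone-type enone C2(=O)–C3=C4 results and no stereocentre is formed.

Step 5
Reactants: 8 2-methyl-2-[(1S,6R)-3-methyl-4-oxo-6-(prop-1-en-2-yl)cyclohex-2-en-1-yl]propanal; 9 allyl methoxymethyl ether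
Product: 11 (4S,5R)-4-[(3S,4S)-3-hydroxy-4-(methoxymethoxy)-2-methylhex-5-en-2-yl]-2-methyl-5-(prop-1-en-2-yl)cyclohex-2-en-1-one, via alkoxyallylborane 10 (not isolated)
Conditions: 9, s-BuLi, THF, −78 °C; (+)-Ipc2BOMe; BF3·OEt2; then 8, −78 °C; HOCH2CH2NH2 work-up
Reagents that add atoms: (+)-B-methoxydiisopinocampheylborane COB([C@H]1C[C@H]2C[C@@H]([C@@H]1C)C2(C)C)[C@H]1C[C@H]2C[C@@H]([C@@H]1C)C2(C)C (retained only in 10)
Why: Brown alkoxyallylboration, in which the (Z)-γ-alkoxyallylborane reacts with the aldehyde far faster than with the enone through a chair transition state, the Z geometry giving the syn C7/C8 relation and the isopinocampheyl groups derived from (−)-α-pinene directing attack to the Re face of C7, so that both new centres are reagent-controlled.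

Step 6
Reactants: 11 (4S,5R)-4-[(3S,4S)-3-hydroxy-4-(methoxymethoxy)-2-methylhex-5-en-2-yl]-2-methyl-5-(prop-1-en-2-yl)cyclohex-2-en-1-one; 12 angelic acid
Product: 14 C7 angelate of 11, via mixed anhydride 13 (not isolated)
Conditions: 12, 2,4,6-trichlorobenzoyl chloride, Et3N, toluene, 25 °C; then 11, 80 °C
Reagents that add atoms: 2,4,6-trichlorobenzoyl chloride O=C(Cl)c1c(Cl)cc(Cl)cc1Cl (retained only in 13)
Why: Yamaguchi-type esterification through a mixed anhydride, the usual way to put angelic acid on a hindered secondary alcohol without Z-to-E isomerisation, and C7 keeps its configuration because its C–O bond is not broken.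

Step 7
Reactants: 14 C7 angelate of 11
Product: 15 7β-angeloyloxy-8α-(methoxymethoxy)-4,10-secolongipina-3,9-dien-2-one
Conditions: second-generation Grubbs catalyst (cat.), toluene, 80 °C
Reagents that add atoms: none
Why: Ring-closing metathesis of the C9 vinyl group with the isopropenyl group on C11 gives the trisubstituted C9=C10 olefin of the carbocycle C5–C6–C7–C8–C9–C10–C11, while the enone and angelate olefins are too electron-poor and hindered to take part and the cis ring fusion is inherited from 6.

Step 8
Reactants: 15 7β-angeloyloxy-8α-(methoxymethoxy)-4,10-secolongipina-3,9-dien-2-one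
Product: 16 7β-angeloyloxy-8α-hydroxy-4,10-secolongipina-3,9-dien-2-one
Conditions: camphorsulfonic acid (cat.), MeOH, 40 °C
Reagents that add atoms: none
Why: Acid-catalysed transacetalisation of the methoxymethyl ether to methanol, a mild medium that the esters, the enone and the trisubstituted olefin tolerate and in which the trans-disposed angelate has little tendency to migrate.

Step 9
Reactants: 16 7β-angeloyloxy-8α-hydroxy-4,10-secolongipina-3,9-dien-2-one
Product: 17 7β-angeloyloxy-9α,10α-epoxy-8α-hydroxy-4,10-secolongipin-3-en-2-one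
Conditions: VO(acac)2 (cat.), t-BuOOH, CH2Cl2, 0 °C
Reagents that add atoms: tert-butyl hydroperoxide CC(C)(C)OO
Why: Hydroxyl-directed vanadium-catalysed epoxidation of a cyclic allylic alcohol delivers oxygen to the face of the C8 hydroxyl group (α, also the convex face of the cis-fused bicycle), which sets C9 and C10 and leaves the electron-poor olefins untouched.

Step 10
Reactants: 17 7β-angeloyloxy-9α,10α-epoxy-8α-hydroxy-4,10-secolongipin-3-en-2-one; 18 (R)-2-methylbutanoic acid
Product: 19 7β-angeloyloxy-9α,10α-epoxy-8α-[(R)-2-methylbutanoyloxy]-4,10-secolongipin-3-en-2-one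
Conditions: 18, DCC, DMAP (cat.), CH2Cl2, 0 °C
Reagents that add atoms: none
Why: Steglich esterification of the only free hydroxyl group under near-neutral conditions, which avoids Payne rearrangement of the epoxy alcohol and keeps the stereocentre of the acid intact.

Step 11
Reactants: 19 7β-angeloyloxy-9α,10α-epoxy-8α-[(R)-2-methylbutanoyloxy]-4,10-secolongipin-3-en-2-one
Product: 22 7β-angeloyloxy-9α-hydroxy-8α-[(R)-2-methylbutanoyloxy]longipinan-2-one, via C10 radical 20 (not isolated), via titanium enolate 21 (not isolated)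
Conditions: Cp2TiCl2, Mn, THF, 25 °C (preformed green Cp2TiCl added slowly to dilute 19); then aq. NaH2PO4
Reagents that add atoms: titanocene dichloride Cl[Ti](Cl)(C1C=CC=C1)C1C=CC=C1 (retained only in 20 and 21)
Why: Cp2TiCl (trivalent titanium) transfers one electron to the epoxide oxygen and the C10–O bond breaks, because this gives the tertiary radical 20 while C9 keeps its oxygen as a titanium alkoxide; the nucleophilic radical adds to C4, the β-carbon of the C2 enone, and a second Cp2TiCl reduces the α-keto radical irreversibly to the tetravalent-titanium enolate 21, which is protonated on work-up. The closest known reaction type is the titanocene-mediated epoxide opening and 4-exo radical conjugate addition that converts the side-chain epoxides of carvone-type cyclohexenones into pinane (bicyclo[3.1.1]heptane) ketones. The cyclobutane C4–C5–C11–C10 closes in the 4-exo-trig mode, and because C10 is already tied to C5 through C9–C8–C7–C6 the same bond closes transannularly the seven-membered ring C4–C5–C6–C7–C8–C9–C10 and the six-membered ring C1–C2–C3–C4–C10–C11. C9 keeps the configuration of the epoxide; C10 and C4 are fixed by the tether, since the planar radical hangs from C11 on the face of the cyclohexenone that also carries C6, can reach C4 only on that face and has C9 held back by the carbocycle, so that its methyl group ends up over the C1–C3 bridge; C3 is set by protonation from the open side and is erased in step 12. The step needs regioselective C–O cleavage and a ring closure faster than hydrogen-atom loss or reduction of the radical: the first is secured by tertiary versus secondary radical stability, the second by the cis ring fusion (the bulky C6 on C5 takes the pseudo-equatorial site and so holds C10 axial on C11 directly above C4), by the fast reduction of the adduct radical and by keeping the titanium concentration low. The esters, the angelate olefin and the ketone are inert to Cp2TiCl under these conditions and lie out of reach of the radical.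

Step 12
Reactants: 22 7β-angeloyloxy-9α-hydroxy-8α-[(R)-2-methylbutanoyloxy]longipinan-2-one
Product: 23 7β-angeloyloxy-2,9α-dihydroxy-8α-[(R)-2-methylbutanoyloxy]longipin-2-en-1-one
Conditions: SeO2, 1,4-dioxane, H2O (trace), 90 °C
Reagents that add atoms: selenium dioxide O=[Se]=O
Why: Riley oxidation, in which SeO2 attacks the enol of the C2 ketone at its only α-methylene (C1) and the resulting 1,2-dione can enolise only towards C3 because C11 is a bridgehead, so that it rests as the diosphenol with the C3 stereocentre erased and the C2=C3 olefin of the target in place.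

Step 13
Reactants: 23 7β-angeloyloxy-2,9α-dihydroxy-8α-[(R)-2-methylbutanoyloxy]longipin-2-en-1-one
Product: 24 C2 enol triflate of 23
Conditions: PhNTf2, Et3N, CH2Cl2, 0 → 25 °C
Reagents that add atoms: N-phenylbis(trifluoromethanesulfonimide) O=S(=O)(N(c1ccccc1)S(=O)(=O)C(F)(F)F)C(F)(F)F
Why: Chemoselective O-sulfonylation of the acidic diosphenol hydroxyl group with a mild triflyl donor and an amine base, against which the hindered C9 alcohol next to quaternary C10 does not compete.

Step 14
Reactants: 24 C2 enol triflate of 23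
Product: 25 7β-angeloyloxy-9α-hydroxy-8α-[(R)-2-methylbutanoyloxy]longipin-2-en-1-one (CNP0206166.1)
Conditions: Pd(OAc)2 (cat.), PPh3, HCO2H, Et3N, DMF, 60 °C
Reagents that add atoms: none
Why: Palladium-catalysed formate reduction of an enol triflate (oxidative addition to zerovalent palladium, formate exchange, loss of CO2, reductive elimination) replaces C2–O by C2–H and gives the target without touching the esters, the enone or any stereocentre.

Compound list
1 | (1S,4R)-p-mentha-2,8-dien-1-ol (hydroxyl and isopropenyl groups on the same ring face) | C[C@@]1(O)C=C[C@H](C(C)=C)CC1 | starting material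
2 | 2-methylpropanoyl chloride (isobutyryl chloride) | CC(C)C(Cl)=O | starting material
3 | (1S,4R)-1-methyl-4-(prop-1-en-2-yl)cyclohex-2-en-1-yl 2-methylpropanoate | CC(C)C(=O)O[C@]1(C)C=C[C@H](C(C)=C)CC1 | intermediate
4 | trimethylsilyl ketene acetal of 3 | CC(C)=C(O[Si](C)(C)C)O[C@]1(C)C=C[C@H](C(C)=C)CC1 | intermediate
5 | trimethylsilyl ester of 6 | C[Si](C)(C)OC(=O)C(C)(C)[C@H]1C=C(C)CC[C@H]1C(C)=C | intermediate
6 | 2-methyl-2-[(1S,6R)-3-methyl-6-(prop-1-en-2-yl)cyclohex-2-en-1-yl]propanoic acid (side chains on C5 and C11 cis) | OC(=O)C(C)(C)[C@H]1C=C(C)CC[C@H]1C(C)=C | intermediate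
7 | 2-methyl-2-[(1S,6R)-3-methyl-6-(prop-1-en-2-yl)cyclohex-2-en-1-yl]propan-1-ol | OCC(C)(C)[C@H]1C=C(C)CC[C@H]1C(C)=C | intermediate
8 | 2-methyl-2-[(1S,6R)-3-methyl-4-oxo-6-(prop-1-en-2-yl)cyclohex-2-en-1-yl]propanal | O=CC(C)(C)[C@H]1C=C(C)C(=O)C[C@H]1C(C)=C | intermediate
9 | allyl methoxymethyl ether (3-(methoxymethoxy)prop-1-ene) | C=CCOCOC | starting material
10 | [(Z)-3-(methoxymethoxy)allyl]diisopinocampheylborane (isopinocampheyl groups from (−)-α-pinene) | COCO/C=C\CB([C@H]1C[C@H]2C[C@@H]([C@@H]1C)C2(C)C)[C@H]1C[C@H]2C[C@@H]([C@@H]1C)C2(C)C | intermediate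
11 | (4S,5R)-4-[(3S,4S)-3-hydroxy-4-(methoxymethoxy)-2-methylhex-5-en-2-yl]-2-methyl-5-(prop-1-en-2-yl)cyclohex-2-en-1-one (C7-OH and C8-O syn) | C=C[C@H](OCOC)[C@@H](O)C(C)(C)[C@H]1C=C(C)C(=O)C[C@H]1C(C)=C | intermediate
12 | angelic acid ((Z)-2-methylbut-2-enoic acid) | C/C=C(/C)C(O)=O | starting material
13 | angelic 2,4,6-trichlorobenzoic anhydride | C/C=C(/C)C(=O)OC(=O)c1c(Cl)cc(Cl)cc1Cl | intermediate
14 | C7 angelate of 11 | C/C=C(/C)C(=O)O[C@H]([C@@H](OCOC)C=C)C(C)(C)[C@H]1C=C(C)C(=O)C[C@H]1C(C)=C | intermediate
15 | 7β-angeloyloxy-8α-(methoxymethoxy)-4,10-secolongipina-3,9-dien-2-one (cis-fused bicyclo[5.4.0]undecadienone) | C/C=C(/C)C(=O)O[C@@H]1[C@@H](OCOC)C=C(C)[C@@H]2CC(=O)C(C)=C[C@@H]2C1(C)C | intermediate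
16 | 7β-angeloyloxy-8α-hydroxy-4,10-secolongipina-3,9-dien-2-one | C/C=C(/C)C(=O)O[C@@H]1[C@@H](O)C=C(C)[C@@H]2CC(=O)C(C)=C[C@@H]2C1(C)C | intermediate
17 | 7β-angeloyloxy-9α,10α-epoxy-8α-hydroxy-4,10-secolongipin-3-en-2-one | C/C=C(/C)C(=O)O[C@@H]1[C@@H](O)[C@H]2O[C@@]2(C)[C@@H]3CC(=O)C(C)=C[C@@H]3C1(C)C | intermediate
18 | (R)-2-methylbutanoic acid | CC[C@@H](C)C(O)=O | starting material
19 | 7β-angeloyloxy-9α,10α-epoxy-8α-[(R)-2-methylbutanoyloxy]-4,10-secolongipin-3-en-2-one | C/C=C(/C)C(=O)O[C@@H]1[C@@H](OC(=O)[C@H](C)CC)[C@H]2O[C@@]2(C)[C@@H]3CC(=O)C(C)=C[C@@H]3C1(C)C | intermediate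
20 | tertiary C10 radical with C9–O–TiClCp2 | C/C=C(/C)C(=O)O[C@@H]1[C@@H](OC(=O)[C@H](C)CC)[C@@H](O[Ti](Cl)(C2C=CC=C2)C2C=CC=C2)[C](C)[C@@H]2CC(=O)C(C)=C[C@@H]2C1(C)C | intermediate
21 | tricyclic C2=C3 titanium enolate with C9–O–TiClCp2 | C/C=C(/C)C(=O)O[C@@H]1[C@@H](OC(=O)[C@H](C)CC)[C@@H](O[Ti](Cl)(C2C=CC=C2)C2C=CC=C2)[C@@]2(C)[C@@H]3CC(O[Ti](Cl)(C4C=CC=C4)C4C=CC=C4)=C(C)[C@H]2[C@@H]3C1(C)C | intermediate
22 | 7β-angeloyloxy-9α-hydroxy-8α-[(R)-2-methylbutanoyloxy]longipinan-2-one (C3 methyl drawn on the C10 side; this centre is inconsequential) | C/C=C(/C)C(=O)O[C@@H]1[C@@H](OC(=O)[C@H](C)CC)[C@@H](O)[C@@]2(C)[C@@H]3CC(=O)[C@H](C)[C@H]2[C@@H]3C1(C)C | intermediate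
23 | 7β-angeloyloxy-2,9α-dihydroxy-8α-[(R)-2-methylbutanoyloxy]longipin-2-en-1-one (diosphenol) | C/C=C(/C)C(=O)O[C@@H]1[C@@H](OC(=O)[C@H](C)CC)[C@@H](O)[C@@]2(C)[C@@H]3C(=O)C(O)=C(C)[C@H]2[C@@H]3C1(C)C | intermediate
24 | C2 enol triflate of 23 | C/C=C(/C)C(=O)O[C@@H]1[C@@H](OC(=O)[C@H](C)CC)[C@@H](O)[C@@]2(C)[C@@H]3C(=O)C(OS(=O)(=O)C(F)(F)F)=C(C)[C@H]2[C@@H]3C1(C)C | intermediate
25 | 7β-angeloyloxy-9α-hydroxy-8α-[(R)-2-methylbutanoyloxy]longipin-2-en-1-one (CNP0206166.1) | C/C=C(/C)C(=O)O[C@@H]1[C@@H](OC(=O)[C@H](C)CC)[C@@H](O)[C@@]2(C)[C@@H]3C(=O)C=C(C)[C@H]2[C@@H]3C1(C)C | target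

Total step count: 14. Longest linear sequence: 14 steps (from 1).

Steps most likely to fail

Step 11. The strained four-membered ring may close too slowly. The C10 radical is then lost by hydrogen-atom transfer to a second titanium centre or by premature reduction. The fallback changes the way the radical is made and runs from 19 back to 22. First, 19 is isomerised on purpose with concentrated excess Cp2TiCl in THF, the known epoxide-to-allylic-alcohol isomerisation. This gives the exo-methylene allylic alcohol 7β-angeloyloxy-9α-hydroxy-10-methylidene-8α-[(R)-2-methylbutanoyloxy]-4,10-secolongipin-3-en-2-one F1. F1 is then submitted to iron-catalysed hydrogen-atom-transfer reductive olefin–enone coupling (Fe(acac)3, PhSiH3, EtOH, 60 °C). Hydrogen-atom transfer to the 1,1-disubstituted olefin regenerates the same C10 radical, its methyl group now made from the methylene. No stoichiometric radical reductant is present, so the radical has time to add to C4 and should give 22.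

Step 12. At 90 °C in the presence of selenium species the angelate may isomerise from Z to E, the C8 acyl group may migrate to the C9 hydroxyl group, or the oxidation may run further than the dione. The fallback replaces direct α-oxidation by a one-carbon detour under neutral conditions and runs from 22 back to 23. Compound 22 is condensed at C1 with tert-butoxybis(dimethylamino)methane (toluene, 60 °C) to the enaminone 1-(dimethylaminomethylidene)-7β-angeloyloxy-9α-hydroxy-8α-[(R)-2-methylbutanoyloxy]longipinan-2-one F2. Its electron-rich C=C bond is then cleaved with singlet oxygen (O2, rose bengal, visible light, CH2Cl2, −20 °C). The resulting 1,2-dione enolises to 23.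

Step 4. Site selectivity may be poor, with attack at the allylic positions of the isopropenyl group, and the double oxidation may stall at one of its two stages. The fallback separates C–H oxidation from alcohol oxidation and uses an ene/[2,3] mechanism for the first; it runs from 7 back to 8. Compound 7 is hydroxylated at C2 with SeO2 (cat.) and t-BuOOH in CH2Cl2. Selenium should attack the more substituted olefin terminus from the ring face opposite to the two side chains. This gives the diol 2-methyl-2-[(1S,4R,6R)-4-hydroxy-3-methyl-6-(prop-1-en-2-yl)cyclohex-2-en-1-yl]propan-1-ol F3. Dess–Martin periodinane then oxidises both carbinols to 8.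

Further compounds
F1 | step 11 | 7β-angeloyloxy-9α-hydroxy-10-methylidene-8α-[(R)-2-methylbutanoyloxy]-4,10-secolongipin-3-en-2-one | C/C=C(/C)C(=O)O[C@@H]1[C@@H](OC(=O)[C@H](C)CC)[C@@H](O)C(=C)[C@@H]2CC(=O)C(C)=C[C@@H]2C1(C)C
F2 | step 12 | 1-(dimethylaminomethylidene)-7β-angeloyloxy-9α-hydroxy-8α-[(R)-2-methylbutanoyloxy]longipinan-2-one | C/C=C(/C)C(=O)O[C@@H]1[C@@H](OC(=O)[C@H](C)CC)[C@@H](O)[C@@]2(C)[C@@H]3C(=CN(C)C)C(=O)[C@H](C)[C@H]2[C@@H]3C1(C)C
F3 | step 4 | 2-methyl-2-[(1S,4R,6R)-4-hydroxy-3-methyl-6-(prop-1-en-2-yl)cyclohex-2-en-1-yl]propan-1-ol | OCC(C)(C)[C@H]1C=C(C)[C@H](O)C[C@H]1C(C)=C
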